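## Retrosynthetic overview

1. Target (germacrane numbering) ⇐ its C3 silyl ether; the ten-membered ring is closed last at C1–C10 by an intramolecular Ni/Cr-catalysed alkenyl iodide–aldehyde coupling that also sets C1.
2. Seco-aldehyde ⇐ cis-α-methylene-γ-butyrolactone carrying both side arms; the C8 angelate is installed and the C1 acetal opened between the two couplings.
3. Lactone ⇐ west (Z)-enal (C1–C6, C15) + east (Z)-2-(bromomethyl)enoate (C7–C14) by a chromium-catalysed 2-(methoxycarbonyl)allylation (C6–C7; sets C6 and C7), then lactonisation.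
4. West ⇐ (Z)-3-iodobut-2-enyl silyl ether (from but-2-yn-1-ol) + 3,3-dimethoxypropanal by asymmetric Ni/Cr coupling (C3–C4; sets C3). East ⇐ (S)-glycidol (C8) + 1-silylvinyl Grignard reagent, then Morita–Baylis–Hillman reaction with methyl acrylate and SN2′ bromination.
5. Ring order: γ-lactone first, ten-membered carbocycle second.

In each of steps 4, 13 and 17, whichever ligand enantiomer gives the drawn configuration is used. Ligand A is N-[2-(4-isopropyl-4,5-dihydrooxazol-2-yl)-6-methylphenyl]methanesulfonamide, and ligand B is C2-symmetric 3,6-di-tert-butyl-1,8-bis(4-isopropyl-4,5-dihydrooxazol-2-yl)-9H-carbazole.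

## Route

Step 1
Reactants: 1 but-2-yn-1-ol
Product: 3 (Z)-3-iodobut-2-en-1-ol, via cyclic alkenylalanate 2 (not isolated)
Conditions: NaAlH2(OCH2CH2OMe)2, THF, 0 °C to rt; then I2, −78 to 0 °C
Reagents that add atoms: iodine, [I][I]
Why: Hydroxyl-directed trans-hydroalumination puts aluminium on C3 in a five-membered alanate, and iodinolysis with retention gives the (Z)-iodide (I cis to CH2OH), which fixes the later C4=C5 geometry.

Step 2
Reactants: 3 (Z)-3-iodobut-2-en-1-ol
Product: 4 (Z)-triethyl[(3-iodobut-2-en-1-yl)oxy]silane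
Conditions: Et3SiCl, imidazole, CH2Cl2, 0 °C
Reagents that add atoms: chlorotriethylsilane, CC[Si](Cl)(CC)CC
Why: Standard silylation of the primary alcohol; the triethylsilyl ether survives the chromium coupling and can later be oxidised directly.

Step 3
Reactants: 5 3,3-dimethoxypropanenitrile
Product: 7 3,3-dimethoxypropanal, via aluminoimine 6 (not isolated)
Conditions: iBu2AlH, Et2O, −78 °C; then aq. NH4Cl/KNaC4H4O6, 0 °C
Reagents that add atoms: water, O
Why: Partial nitrile reduction stops at the N-aluminoimine at −78 °C, and buffered hydrolysis frees the aldehyde without touching the dimethyl acetal.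

Step 4
Reactants: 4 (Z)-triethyl[(3-iodobut-2-en-1-yl)oxy]silane; 7 3,3-dimethoxypropanal
Product: 8 (3S,4Z)-1,1-dimethoxy-4-methyl-6-(triethylsilyloxy)hex-4-en-3-ol
Conditions: CrCl2 (10 mol%), ligand A (11 mol%, enantiomer chosen for (S)-8), proton sponge (11 mol%), NiCl2(neocuproine) (2 mol%), Mn, Cp2ZrCl2, LiCl, MeCN, rt; aq. work-up
Reagents that add atoms: none
Why: Catalytic asymmetric Nozaki–Hiyama–Kishi coupling: zerovalent nickel inserts into the C–I bond with retention, the alkenyl group passes to trivalent chromium carrying ligand A and adds to the Re face of 7 to set C3 as S, while Cp2ZrCl2 frees chromium from the alkoxide and Mn returns it to the divalent state.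

Step 5
Reactants: 8 (3S,4Z)-1,1-dimethoxy-4-methyl-6-(triethylsilyloxy)hex-4-en-3-ol
Product: 9 (3S,4Z)-3-(tert-butyldimethylsilyloxy)-1,1-dimethoxy-4-methyl-6-(triethylsilyloxy)hex-4-ene
Conditions: tBuMe2SiCl, imidazole, DMAP (cat.), DMF, rt
Reagents that add atoms: tert-butylchlorodimethylsilane, CC(C)(C)[Si](C)(C)Cl
Why: Silylation of the secondary allylic alcohol under chloride/imidazole conditions, which (unlike silyl triflates) leave the dimethyl acetal alone.

Step 6
Reactants: 9 (3S,4Z)-3-(tert-butyldimethylsilyloxy)-1,1-dimethoxy-4-methyl-6-(triethylsilyloxy)hex-4-ene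
Product: 10 (2Z,4S)-4-(tert-butyldimethylsilyloxy)-6,6-dimethoxy-3-methylhex-2-enal
Conditions: (COCl)2, DMSO, CH2Cl2, −78 to −30 °C; Et3N, −78 to 0 °C
Reagents that add atoms: none
Why: Under Swern conditions a primary triethylsilyl ether goes straight to the aldehyde (the ether oxygen attacks the chlorosulfonium salt with loss of Et3SiCl) while the secondary TBS ether and the acetal are inert, and the low temperature keeps the Z geometry.

Step 7
Reactants: 11 (S)-glycidol; 12 (1-bromovinyl)trimethylsilane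
Product: 14 (2R)-4-(trimethylsilyl)pent-4-ene-1,2-diol, via Grignard reagent 13 (not isolated)
Conditions: Mg, THF, 50 °C (2.3 equiv of 13); CuI (10 mol%), −30 to 0 °C; aq. NH4Cl
Reagents that add atoms: none
Why: Copper-catalysed SN2 opening of the epoxide at its CH2 terminus by the vinyl Grignard reagent; the C8 centre comes unchanged from (S)-glycidol (one equivalent of 13 is consumed by the hydroxyl).

Step 8
Reactants: 14 (2R)-4-(trimethylsilyl)pent-4-ene-1,2-diol
Product: 15 (2R)-1,2-bis(triethylsilyloxy)-4-(trimethylsilyl)pent-4-ene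
Conditions: Et3SiCl, imidazole, DMF, 0 °C to rt
Reagents that add atoms: chlorotriethylsilane, CC[Si](Cl)(CC)CC
Why: Exhaustive silylation; two triethylsilyl ethers are chosen so that the primary one can be oxidised selectively.

Step 9
Reactants: 15 (2R)-1,2-bis(triethylsilyloxy)-4-(trimethylsilyl)pent-4-ene
Product: 16 (2R)-4-iodo-1,2-bis(triethylsilyloxy)pent-4-ene
Conditions: N-iodosuccinimide, MeCN/ClCH2CN (4:1), 0 °C to rt
Reagents that add atoms: N-iodosuccinimide, O=C1CCC(=O)N1I
Why: Iododesilylation of the 2-silyl-1-alkene (iodonium formation, then loss of the silyl group) exchanges SiMe3 for I at C10 and leaves the silyl ethers intact.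

Step 10
Reactants: 16 (2R)-4-iodo-1,2-bis(triethylsilyloxy)pent-4-ene
Product: 17 (2R)-4-iodo-2-(triethylsilyloxy)pent-4-enal
Conditions: (COCl)2, DMSO, CH2Cl2, −78 to −40 °C; Et3N, −78 to −20 °C
Reagents that add atoms: none
Why: Swern oxidation of a bis(triethylsilyl) ether attacks only the primary ether, giving the α-silyloxy aldehyde without epimerisation at low temperature.

Step 11
Reactants: 17 (2R)-4-iodo-2-(triethylsilyloxy)pent-4-enal; 18 methyl acrylate
Product: 19 methyl (4R)-3-hydroxy-6-iodo-2-methylidene-4-(triethylsilyloxy)hept-6-enoate (both C3 epimers)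
Conditions: DABCO (0.5 equiv), neat 18, rt, 2–3 d
Reagents that add atoms: none
Why: Morita–Baylis–Hillman reaction: DABCO adds to the acrylate and the resulting enolate adds to the inductively activated α-silyloxy aldehyde; the new carbinol centre is lost in the next step, so its configuration is irrelevant.

Step 12
Reactants: 19 methyl (4R)-3-hydroxy-6-iodo-2-methylidene-4-(triethylsilyloxy)hept-6-enoate
Product: 20 methyl (2Z,4R)-2-(bromomethyl)-6-iodo-4-(triethylsilyloxy)hepta-2,6-dienoate
Conditions: N-bromosuccinimide, Me2S, CH2Cl2, 0 °C to rt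
Reagents that add atoms: N-bromosuccinimide, O=C1CCC(=O)N1Br
Why: Corey–Kim-type activation of the allylic alcohol and SN2′ attack of bromide at the CH2 terminus give the thermodynamically preferred (Z)-2-(bromomethyl)enoate, with C8 trans to the ester.

Step 13
Reactants: 10 (2Z,4S)-4-(tert-butyldimethylsilyloxy)-6,6-dimethoxy-3-methylhex-2-enal; 20 methyl (2Z,4R)-2-(bromomethyl)-6-iodo-4-(triethylsilyloxy)hepta-2,6-dienoate
Product: 22 (4S,5S)-5-[(1Z,3S)-3-(tert-butyldimethylsilyloxy)-5,5-dimethoxy-2-methylpent-1-en-1-yl]-4-[(1R)-3-iodo-1-(triethylsilyloxy)but-3-en-1-yl]-3-methylideneoxolan-2-one (cis lactone), via syn hydroxy ester 21 (not isolated)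
Conditions: CrCl2 (10 mol%), ligand B (12 mol%, the enantiomer that gives 21), iPr2NEt (30 mol%), Mn, Cp2ZrCl2, THF/MeCN, 0 °C; aq. work-up; then PPTS (cat.), PhMe, 40 °C
Reagents that add atoms: none
Why: Proposed new method: a ligand-controlled, chromium-catalysed syn-selective 2-(methoxycarbonyl)allylation that joins two chiral fragments. Divalent chromium (regenerated by Mn) reduces the allylic C–Br bond of 20 to a trivalent allylchromium in which the ester keeps the C8 branch cis to CH2Cr, so the closed Zimmerman–Traxler chair with the enal substituent equatorial gives the syn adduct 21 and hence the cis lactone. The tridentate bis(oxazolinyl)carbazole on chromium selects the Re face of 10 (6S), which through the chair fixes C7; this is predicted to be the matched case for the 8R centre (H-8 in the olefin plane by allylic 1,3-strain, C9 anti to the incoming aldehyde, OSiEt3 outside). Cp2ZrCl2 takes the alkoxide off chromium to close the cycle, and without nickel the vinyl iodide is inert. Closest known reaction type: the chromium-catalysed enantioselective Nozaki–Hiyama 2-(alkoxycarbonyl)allylation of aldehydes with achiral 2-(bromomethyl)acrylates, and the stoichiometric Zn, In or CrCl2 Barbier lactonisation of γ-substituted bromides; neither has been shown with catalyst control over a γ-branched, δ-oxygenated chiral bromide or on a (Z)-enal.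

Step 14
Reactants: 22 cis lactone with C8 triethylsilyl ether
Product: 23 (4R,5S)-5-[(1Z,3S)-3-(tert-butyldimethylsilyloxy)-5,5-dimethoxy-2-methylpent-1-en-1-yl]-4-[(1R)-1-hydroxy-3-iodobut-3-en-1-yl]-3-methylideneoxolan-2-one
Conditions: PPTS (20 mol%), MeOH/CH2Cl2 (1:1), 0 °C
Reagents that add atoms: none
Why: Acid-catalysed methanolysis removes the secondary triethylsilyl ether about a hundred times faster than the allylic TBS ether, and the dimethyl acetal is degenerate in methanol.

Step 15
Reactants: 23 C8 alcohol; 24 angelic acid [(Z)-2-methylbut-2-enoic acid]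
Product: 26 (1R)-1-{(4R,5S)-5-[(1Z,3S)-3-(tert-butyldimethylsilyloxy)-5,5-dimethoxy-2-methylpent-1-en-1-yl]-3-methylidene-2-oxooxolan-4-yl}-3-iodobut-3-en-1-yl (2Z)-2-methylbut-2-enoate, via mixed anhydride 25 (not isolated)
Conditions: 2,4,6-Cl3C6H2COCl, Et3N, PhMe, rt; then 23, PhMe, 75 °C
Reagents that add atoms: none
Why: Yamaguchi-type esterification through the mixed anhydride without DMAP acylates the hindered C8 alcohol while avoiding Z to E isomerisation of the angelate.

Step 16
Reactants: 26 C8 angelate with C1 dimethyl acetal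
Product: 28 (1R)-1-{(4R,5S)-5-[(1Z,3S)-3-(tert-butyldimethylsilyloxy)-2-methyl-5-oxopent-1-en-1-yl]-3-methylidene-2-oxooxolan-4-yl}-3-iodobut-3-en-1-yl (2Z)-2-methylbut-2-enoate, via collidinium adduct 27 (not isolated)
Conditions: Et3SiOTf, 2,4,6-collidine, CH2Cl2, 0 °C; then H2O
Reagents that add atoms: water, O
Why: The silyl triflate/collidine pair converts the dimethyl acetal into a collidinium N,O-acetal that water hydrolyses to the aldehyde under non-acidic conditions, sparing the TBS ether, the angelate and the lactone and avoiding β-elimination.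

Step 17
Reactants: 28 seco-aldehyde with C10 vinyl iodide
Product: 29 (1R,3S,6S,7R,8R)-3-(tert-butyldimethylsilyloxy)-1-hydroxy-8-[(2Z)-2-methylbut-2-enoyloxy]germacra-4Z,10(14),11(13)-trien-12,6-olide
Conditions: CrCl2 (20 mol%), ligand A (22 mol%, enantiomer chosen for the 1R configuration), proton sponge (22 mol%), NiCl2(neocuproine) (5 mol%), Mn, Cp2ZrCl2, LiCl, MeCN, 2 mM (syringe pump), rt; aq. work-up
Reagents that add atoms: none
Why: Intramolecular Ni/Cr-catalysed Nozaki–Hiyama–Kishi coupling: zerovalent nickel inserts into the C10–I bond, the alkenyl group passes to trivalent chromium and adds to the C1 aldehyde; the cis lactone and the Z olefin hold both arms on one face so that ten-membered ring closure beats dimerisation at high dilution, and in this cyclisation C10 has to add to the Si face of C1=O to give the 1R alcohol (1,3-syn to C3–OTBS).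

Step 18
Reactants: 29 C3 silyl ether of the target
Product: 30 (1R,3S,6S,7R,8R)-1,3-dihydroxy-8-[(2Z)-2-methylbut-2-enoyloxy]germacra-4Z,10(14),11(13)-trien-12,6-olide (target, 6,7-cis-fused)
Conditions: HF·pyridine, pyridine, THF, 0 °C to rt
Reagents that add atoms: none
Why: Buffered fluoride cleavage of the allylic TBS ether; the angelate, the α-methylene lactone and the allylic alcohols are stable to HF·pyridine.

## Compound list

1 | but-2-yn-1-ol | CC#CCO | starting material
2 | sodium 2,2-bis(2-methoxyethoxy)-3-methyl-2,5-dihydro-1,2-oxaaluminol-2-uide (cyclic alkenylalanate) | [Na+].CC1=CCO[Al-]1(OCCOC)OCCOC | intermediate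
3 | (Z)-3-iodobut-2-en-1-ol | C/C(I)=C/CO | intermediate
4 | (Z)-triethyl[(3-iodobut-2-en-1-yl)oxy]silane | C/C(I)=C/CO[Si](CC)(CC)CC | intermediate
5 | 3,3-dimethoxypropanenitrile | COC(CC#N)OC | starting material
6 | N-(diisobutylalumanyl)-3,3-dimethoxypropan-1-imine | COC(CC=N[Al](CC(C)C)CC(C)C)OC | intermediate
7 | 3,3-dimethoxypropanal | COC(CC=O)OC | intermediate
8 | (3S,4Z)-1,1-dimethoxy-4-methyl-6-(triethylsilyloxy)hex-4-en-3-ol | CC[Si](CC)(CC)OC/C=C(/C)[C@@H](O)CC(OC)OC | intermediate
9 | (3S,4Z)-3-(tert-butyldimethylsilyloxy)-1,1-dimethoxy-4-methyl-6-(triethylsilyloxy)hex-4-ene | CC[Si](CC)(CC)OC/C=C(/C)[C@@H](O[Si](C)(C)C(C)(C)C)CC(OC)OC | intermediate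
10 | (2Z,4S)-4-(tert-butyldimethylsilyloxy)-6,6-dimethoxy-3-methylhex-2-enal | O=C/C=C(/C)[C@@H](O[Si](C)(C)C(C)(C)C)CC(OC)OC | intermediate
11 | (S)-glycidol [(2S)-oxiran-2-ylmethanol] | OC[C@H]1CO1 | starting material
12 | (1-bromovinyl)trimethylsilane | C=C(Br)[Si](C)(C)C | starting material
13 | [1-(trimethylsilyl)vinyl]magnesium bromide | C=C([Mg]Br)[Si](C)(C)C | intermediate
14 | (2R)-4-(trimethylsilyl)pent-4-ene-1,2-diol | C=C([Si](C)(C)C)C[C@@H](O)CO | intermediate
15 | (2R)-1,2-bis(triethylsilyloxy)-4-(trimethylsilyl)pent-4-ene | C=C([Si](C)(C)C)C[C@@H](O[Si](CC)(CC)CC)CO[Si](CC)(CC)CC | intermediate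
16 | (2R)-4-iodo-1,2-bis(triethylsilyloxy)pent-4-ene | C=C(I)C[C@@H](O[Si](CC)(CC)CC)CO[Si](CC)(CC)CC | intermediate
17 | (2R)-4-iodo-2-(triethylsilyloxy)pent-4-enal | C=C(I)C[C@@H](O[Si](CC)(CC)CC)C=O | intermediate
18 | methyl acrylate | C=CC(=O)OC | starting material
19 | methyl (4R)-3-hydroxy-6-iodo-2-methylidene-4-(triethylsilyloxy)hept-6-enoate (C3 epimers) | C=C(I)C[C@@H](O[Si](CC)(CC)CC)C(O)C(=C)C(=O)OC | intermediate
20 | methyl (2Z,4R)-2-(bromomethyl)-6-iodo-4-(triethylsilyloxy)hepta-2,6-dienoate | C=C(I)C[C@@H](O[Si](CC)(CC)CC)/C=C(/C(=O)OC)CBr | intermediate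
21 | methyl (3S,4S,5Z,7S)-7-(tert-butyldimethylsilyloxy)-4-hydroxy-3-[(1R)-3-iodo-1-(triethylsilyloxy)but-3-en-1-yl]-9,9-dimethoxy-6-methyl-2-methylidenenon-5-enoate | C=C(C(=O)OC)[C@@H]([C@@H](O)/C=C(/C)[C@@H](O[Si](C)(C)C(C)(C)C)CC(OC)OC)[C@H](O[Si](CC)(CC)CC)CC(I)=C | intermediate
22 | (4S,5S)-5-[(1Z,3S)-3-(tert-butyldimethylsilyloxy)-5,5-dimethoxy-2-methylpent-1-en-1-yl]-4-[(1R)-3-iodo-1-(triethylsilyloxy)but-3-en-1-yl]-3-methylideneoxolan-2-one | C=C1C(=O)O[C@@H](/C=C(/C)[C@@H](O[Si](C)(C)C(C)(C)C)CC(OC)OC)[C@H]1[C@H](O[Si](CC)(CC)CC)CC(I)=C | intermediate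
23 | (4R,5S)-5-[(1Z,3S)-3-(tert-butyldimethylsilyloxy)-5,5-dimethoxy-2-methylpent-1-en-1-yl]-4-[(1R)-1-hydroxy-3-iodobut-3-en-1-yl]-3-methylideneoxolan-2-one | C=C1C(=O)O[C@@H](/C=C(/C)[C@@H](O[Si](C)(C)C(C)(C)C)CC(OC)OC)[C@H]1[C@H](O)CC(I)=C | intermediate
24 | angelic acid [(Z)-2-methylbut-2-enoic acid] | C/C=C(/C)C(=O)O | starting material
25 | (Z)-2-methylbut-2-enoic 2,4,6-trichlorobenzoic anhydride | C/C=C(/C)C(=O)OC(=O)c1c(Cl)cc(Cl)cc1Cl | intermediate
26 | (1R)-1-{(4R,5S)-5-[(1Z,3S)-3-(tert-butyldimethylsilyloxy)-5,5-dimethoxy-2-methylpent-1-en-1-yl]-3-methylidene-2-oxooxolan-4-yl}-3-iodobut-3-en-1-yl (2Z)-2-methylbut-2-enoate | C=C1C(=O)O[C@@H](/C=C(/C)[C@@H](O[Si](C)(C)C(C)(C)C)CC(OC)OC)[C@H]1[C@H](OC(=O)/C(C)=C\C)CC(I)=C | intermediate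
27 | 1-[1-methoxy-(C1 of the side chain of 26)]-2,4,6-trimethylpyridinium triflate (collidinium N,O-acetal of 26, both epimers at the acetal carbon) | C=C1C(=O)O[C@@H](/C=C(/C)[C@@H](O[Si](C)(C)C(C)(C)C)CC(OC)[n+]2c(C)cc(C)cc2C)[C@H]1[C@H](OC(=O)/C(C)=C\C)CC(I)=C.[O-]S(=O)(=O)C(F)(F)F | intermediate
28 | (1R)-1-{(4R,5S)-5-[(1Z,3S)-3-(tert-butyldimethylsilyloxy)-2-methyl-5-oxopent-1-en-1-yl]-3-methylidene-2-oxooxolan-4-yl}-3-iodobut-3-en-1-yl (2Z)-2-methylbut-2-enoate | C=C1C(=O)O[C@@H](/C=C(/C)[C@@H](O[Si](C)(C)C(C)(C)C)CC=O)[C@H]1[C@H](OC(=O)/C(C)=C\C)CC(I)=C | intermediate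
29 | (1R,3S,6S,7R,8R)-3-(tert-butyldimethylsilyloxy)-1-hydroxy-8-[(2Z)-2-methylbut-2-enoyloxy]germacra-4Z,10(14),11(13)-trien-12,6-olide | C=C1C(=O)O[C@H]2/C=C(/C)[C@@H](O[Si](C)(C)C(C)(C)C)C[C@@H](O)C(=C)C[C@@H](OC(=O)/C(C)=C\C)[C@@H]12 | intermediate
30 | (1R,3S,6S,7R,8R)-1,3-dihydroxy-8-[(2Z)-2-methylbut-2-enoyloxy]germacra-4Z,10(14),11(13)-trien-12,6-olide | C=C1C(=O)O[C@H]2/C=C(/C)[C@@H](O)C[C@@H](O)C(=C)C[C@@H](OC(=O)/C(C)=C\C)[C@@H]12 | target

## Step count and risks

Total step count: 18.
Longest linear sequence: 12 steps (steps 7–12, then 13–18, from 11 or 12). The west branch from 1 is 5 + 6 = 11 steps.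

Steps most likely to fail:

Step 11 (Morita–Baylis–Hillman on the α-silyloxy aldehyde). The risks are a slow reaction, erosion of C8 and silyl migration. Fallback: the acrylate α-anion is made beforehand instead of being generated by amine catalysis. Hydroalumination of methyl propiolate with iBu2AlH/HMPA (THF, 0 °C) gives [1-(methoxycarbonyl)vinyl]diisobutylaluminium F1, which adds to the aldehyde within minutes at −78 to 0 °C. This sets out from 17 and comes back to the route at 19.

Step 13 (the proposed chromium-catalysed union). The risks are poor turnover and insufficient catalyst control over C6/C7 relative to C8. Fallback, all known chemistry, replaces the redox-metal allylation by a boron allylation. The alcohol 19 is acetylated (Ac2O, pyridine, DMAP) to methyl (4R)-3-acetoxy-6-iodo-2-methylidene-4-(triethylsilyloxy)hept-6-enoate F2. Copper-catalysed SN2′ borylation (B2pin2, CuCl, LiCl, KOAc, DMF, rt) then gives methyl (2E,4R)-6-iodo-2-[(4,4,5,5-tetramethyl-1,3,2-dioxaborolan-2-yl)methyl]-4-(triethylsilyloxy)hepta-2,6-dienoate F3, with C8 trans to the ester. F3 and 10 in toluene at 80 °C react through the closed chair to the syn borate, which lactonises (PPTS). This sets out from 19 (with 10) and comes back at 22.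

Step 17 (ten-membered ring closure that also sets C1). The risk is low or mismatched facial control at C1. Fallback: C1 is set by ketone reduction instead of in the C–C bond-forming event. Ring closure without a chiral ligand (CrCl2 4 equiv, NiCl2 2 mol%, DMSO/THF, 2 mM) gives 29 together with its C1 epimer, (1S,3S,6S,7R,8R)-3-(tert-butyldimethylsilyloxy)-1-hydroxy-8-angeloyloxygermacra-4Z,10(14),11(13)-trien-12,6-olide F4. The mixture is oxidised (Dess–Martin periodinane, NaHCO3, CH2Cl2) to the enone (3S,6S,7R,8R)-3-(tert-butyldimethylsilyloxy)-1-oxo-8-angeloyloxygermacra-4Z,10(14),11(13)-trien-12,6-olide F5. Corey–Bakshi–Shibata reduction ((S)-methyl oxazaborolidine, BH3·SMe2, −40 °C) then gives the 1R alcohol by reagent control. This sets out from 28 and comes back at 29.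

Further compounds

F1 | step 11 | [1-(methoxycarbonyl)vinyl]diisobutylaluminium | C=C([Al](CC(C)C)CC(C)C)C(=O)OC
F2 | step 13 | methyl (4R)-3-acetoxy-6-iodo-2-methylidene-4-(triethylsilyloxy)hept-6-enoate (C3 epimers) | C=C(I)C[C@@H](O[Si](CC)(CC)CC)C(OC(C)=O)C(=C)C(=O)OC
F3 | step 13 | methyl (2E,4R)-6-iodo-2-[(4,4,5,5-tetramethyl-1,3,2-dioxaborolan-2-yl)methyl]-4-(triethylsilyloxy)hepta-2,6-dienoate | C=C(I)C[C@@H](O[Si](CC)(CC)CC)/C=C(/C(=O)OC)CB1OC(C)(C)C(C)(C)O1
F4 | step 17 | (1S,3S,6S,7R,8R)-3-(tert-butyldimethylsilyloxy)-1-hydroxy-8-[(2Z)-2-methylbut-2-enoyloxy]germacra-4Z,10(14),11(13)-trien-12,6-olide | C=C1C(=O)O[C@H]2/C=C(/C)[C@@H](O[Si](C)(C)C(C)(C)C)C[C@H](O)C(=C)C[C@@H](OC(=O)/C(C)=C\C)[C@@H]12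
F5 | step 17 | (3S,6S,7R,8R)-3-(tert-butyldimethylsilyloxy)-8-[(2Z)-2-methylbut-2-enoyloxy]-1-oxogermacra-4Z,10(14),11(13)-trien-12,6-olide | C=C1C(=O)O[C@H]2/C=C(/C)[C@@H](O[Si](C)(C)C(C)(C)C)CC(=O)C(=C)C[C@@H](OC(=O)/C(C)=C\C)[C@@H]12
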